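# Proposed synthesis of the trimeric acylphloroglucinol 35 (Filixsäure) through a cyclobutenone–ynol ether benzannulation of ring B

Compound numbers are those of the steps below.

## Analysis of the target

The target 35 is a linear trimer of three six-membered carbocycles joined by two methylene bridges. Ring A is a 2-butanoyl-6,6-dimethylcyclohexadienone with two enolic hydroxyls (an enolised β-triketone). Ring B is a butanoylphloroglucinol in which every carbon is substituted: B1 bridge to ring A, B2 OH, B3 bridge to ring C, B4 OH, B5 butanoyl, B6 OH. Ring C is a butanoyl-methylphloroglucinol whose C4 oxygen, between the methyl and the butanoyl group, is the only methylated one. There is no stereocentre; the only isomerism is the keto–enol tautomerism of ring A, so only constitution has to be controlled. The sensitive features are seven acidic, oxidisable enol and phenol hydroxyls, three chelated ketones and, above all, the two bridges, which in the free polyphenol can be cleaved and re-formed through quinone-methide-type fragments under acid or base, scrambling the rings. The difficulty is that ring B is a hexasubstituted hub between two different arms, which condensations with one-carbon electrophiles cannot tell apart, while one oxygen of seven is methylated and three butanoyl groups sit on defined carbons. The strategy rests on ring B: a cut through B6–B1 and B2–B3 divides 35 into two halves of similar size, one holding B3–B6 with the bridge to ring C and the other B1 and B2 with the bridge to ring A, which is the atom pattern of a 3-alkoxycyclobutenone (four ring carbons, oxygen on B4) and an ynol ether (two ring carbons, oxygen on B2), the partners of a benzannulation through vinylketenes.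

## Retrosynthetic reasoning

**35 back to 34 and 33.** Only oxygen–protecting-group bonds are cut. The six benzyl groups of 34 (two on each ring) leave together by hydrogenolysis, a neutral step, so the free polyphenol 35 never meets acid, base or fluoride. The B2 oxygen cannot be a benzyl ether (see the key disconnection). It is a triisopropylsilyl ether in 33 and is freed one step earlier, while all other oxygens are still masked.

**33 back to 32 and 31.** The B5–acyl bond is cut. B5 is the only ring carbon of the skeleton that bears hydrogen, so the Friedel–Crafts acylation has no choice of position. It is placed before the deprotection: acylating the free polyphenol would expose unprotected bridges to a Lewis acid, whereas in 32 every oxygen is capped and ring B is a 1,3,5-trioxygenated arene. The cost is one step, benzylation of the B6 hydroxyl of 31, which keeps the acyl group off oxygen.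

**31 back to 18 and 26 (key disconnection).** Ring B is opened through B6–B1 and B2–B3. Cyclobutenone 18 supplies B6 (carbonyl), B3 (with the arm to protected ring C), B4 (benzyloxy) and B5 (CH2). Ynol silyl ether 26 supplies B1 (with the arm to protected ring A) and B2. The cut is made here because it is the only one that puts the two different arms on two different partners, so they cannot be interchanged, and gives halves of similar size. Forward, heat has to open 18 to vinylketene 27, which adds 26 with the orientation fixed by the polarity of the ynol ether. Ring opening of 28 and six-electron closure of 29 then give the arene by way of 30. The alkyne oxygen is silylated: a benzyl ynol ether undergoes a [3,3] shift below the temperature at which 18 opens, and the silyl ether has no such pathway.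

**26 back to 23, 21, 20 and 19.** The O–Si bond and the C(sp)–O bond of 26 are cut, leading to terminal alkyne 23. The forward step is oxidation of the acetylide 24 to ynolate 25 and O-silylation. The two benzyl enol ethers of 23 come from diol 21 and two equivalents of 10, transferred one after the other by way of 22. The propargyl group of 21 is attached to the only CH carbon of 20. Compound 20 is the gem-dimethylation product of commercial 19. The butanoyl group of ring A is thus present from the first compound.

**18 back to 17, and 17 back to 9 and 13.** The four-membered ring is cut through C1–C2 and C3–C4 into ynol ether 17 and a two-carbon unit that is generated in the flask. A benzyl ynol ether is acceptable here because 17 is made and consumed at or below room temperature, and the benzyl group ends as the B4 protecting group. Compound 17 is cut at its sp–sp3 bond into benzylic bromide 9 and zinc acetylide 16. The latter is generated from dichlorovinyl ether 13, which comes from 10 and 11.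

**9 back to 1.** The bromomethyl group of 9 is traced through alcohol 8 to aldehyde 7, formed by formylation of the only open ring carbon of 5. The oxygen pattern of 5 is set on ketone 2, the acylation product of 1. The para hydroxyl and the less hindered ortho hydroxyl are benzylated (3, then 4). The hydroxyl left between methyl and carbonyl is then methylated.

## Alternatives that were turned down

**Alternative 1:** Ring B is cut through B3–B4 and B5–B6. The forward step joins a 1-methoxy-1,3-bis(trimethylsilyloxy)diene A2, which carries the ring A arm on C2 and the ring C arm on C4, with 1-(benzyloxy)hex-1-yn-3-one A3. The diene terminus adds to the benzyloxy-bearing alkyne carbon and the resulting carbanion closes on the ester carbon with loss of the ester methoxy group, giving A1.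
- For: the B5 butanoyl group arrives with A3, so no acylation of ring B is needed; on this point it is stronger than the chosen route, which spends steps 15 and 16 on it.
- Against: A2 needs two different, reactive arylmethyl groups on the α and γ carbons of a β-keto ester and then a fully substituted bis(silyl) dienolate. The conjugate addition is normally run with a strong Lewis acid, which threatens the benzyl enol ethers of ring A. Attack at the ketone of A3 instead of the alkyne would give an isomeric ring. Rings A and C of A1 lack their butanoyl groups, so two C-acylations remain, one on a vinylogous ester carbon of ring A.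
- Comparison: the chosen route carries the butanoyl groups of rings A and C from the first steps, uses a neutral thermal ring formation, and its regiochemistry follows from the polarity of 26 alone.

**Alternative 2:** Ring C is cut through C2–C3 and C4–C5. The forward step heats the 3-(benzyloxy)-4-(arylmethyl)cyclobutenone A5, which carries the protected A–B unit, with 1-methoxyprop-1-yne A6 and gives phenol A4.
- For: A6 is a small, unhindered alkoxyalkyne of the kind for which this benzannulation is best established, so the ring-forming step is sterically easier than the union of 18 and 26. The methyl and methoxy groups of ring C are placed by the alkyne, with no selective O-alkylation; on both points it is stronger than the chosen route, which depends on step 2.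
- Against: the last and simplest ring is built from a two-carbon piece on an advanced intermediate. The hexasubstituted ring B with its two different arms, which is the actual problem, must already exist in A5 and be made by other chemistry. A4 still lacks the C5 butanoyl group.
- Comparison: the chosen route is convergent and makes the hub itself, each half arriving with its bridge carbon already attached.

**Alternative 3:** Ring C is cut through C3–C4 and C5–C6. The forward step joins the 1-methoxy-1,3-bis(trimethylsilyloxy)penta-1,3-diene A8, which carries the protected A–B arylmethyl group on C2, with 1-methoxyhex-1-yn-3-one A9, giving A7 with loss of the ester methoxy group.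
- For: ring C is formed complete, with methyl, methoxy, butanoyl and both hydroxyls; on this point it is stronger than the chosen route, which needs six steps for the ring C arm.
- Against: it is linear like alternative 2 and needs the A–B unit first. It has the Lewis acid and regiochemistry problems of alternative 1. A7 lacks the butanoyl groups of both ring A and ring B, so two late acylations remain.
- Comparison: the chosen route leaves one acylation, at the only open carbon of a fully protected intermediate, and builds ring B rather than presupposing it.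

Key step: step 14

Assumption: the double O-benzylation of ring A (step 12) is written for the 3,5-bis(benzyloxy)cyclohexa-2,4-dienone isomer 23; a regioisomeric bis(enol ether) would react alike at the alkyne and would give the same ring A in step 18.

## Route

Step 1
Reactants: 1 2-methylbenzene-1,3,5-triol
Product: 2 1-(2,4,6-trihydroxy-3-methylphenyl)butan-1-one
Conditions: PrCOCl (1.05 equiv), AlCl3, PhNO2–CH2Cl2, 0 °C → 50 °C; aq. HCl
Reagents that add atoms: butanoyl chloride, CCCC(=O)Cl
Why: Friedel–Crafts C-acylation of the symmetric triol; the two open ring carbons are equivalent and the first acyl group slows a second acylation.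

Step 2
Reactants: 2 1-(2,4,6-trihydroxy-3-methylphenyl)butan-1-one
Product: 4 1-[4,6-bis(benzyloxy)-2-hydroxy-3-methylphenyl]butan-1-one, via 4-O-benzyl ether 3 (not isolated)
Conditions: BnBr (2.05 equiv), K2CO3, acetone, reflux
Reagents that add atoms: benzyl bromide, BrCc1ccccc1
Why: Williamson etherification under weak base: the para hydroxyl is the most acidic and reacts first, then the ortho hydroxyl next to the ring hydrogen; the hydroxyl between methyl and carbonyl is the most hindered and the more strongly chelated, so it should stay free.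

Step 3
Reactants: 4 1-[4,6-bis(benzyloxy)-2-hydroxy-3-methylphenyl]butan-1-one
Product: 5 1-[4,6-bis(benzyloxy)-2-methoxy-3-methylphenyl]butan-1-one
Conditions: MeI (excess), K2CO3, DMF, 50 °C
Reagents that add atoms: iodomethane, CI
Why: Williamson methylation of the remaining chelated phenol in a dipolar aprotic solvent; this places the single O-methyl group of ring C between the methyl and the butanoyl group.

Step 4
Reactants: 5 1-[4,6-bis(benzyloxy)-2-methoxy-3-methylphenyl]butan-1-one
Product: 7 2,6-bis(benzyloxy)-3-butanoyl-4-methoxy-5-methylbenzaldehyde, via aryl iminium chloride 6 (not isolated)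
Conditions: POCl3, DMF, 0 °C → rt; then ice–water
Reagents that add atoms: N,N-dimethylformamide, CN(C)C=O; water, O
Why: Vilsmeier–Haack formylation at the only open ring carbon, which is ortho to two alkoxy groups and para to the third; the flanked ketone is twisted out of conjugation, and at or below room temperature its chloroformylation through the enol should be slower than attack on the ring.

Step 5
Reactants: 7 2,6-bis(benzyloxy)-3-butanoyl-4-methoxy-5-methylbenzaldehyde
Product: 8 1-[2,4-bis(benzyloxy)-3-(hydroxymethyl)-6-methoxy-5-methylphenyl]butan-1-one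
Conditions: NaBH4 (0.3 equiv), THF–MeOH, 0 °C
Reagents that add atoms: none
Why: Chemoselective hydride reduction; the aldehyde reacts far faster than the di-ortho-substituted aryl ketone with a limited charge of NaBH4 at 0 °C.

Step 6
Reactants: 8 1-[2,4-bis(benzyloxy)-3-(hydroxymethyl)-6-methoxy-5-methylphenyl]butan-1-one
Product: 9 1-[2,4-bis(benzyloxy)-3-(bromomethyl)-6-methoxy-5-methylphenyl]butan-1-one
Conditions: PBr3 (0.4 equiv), CH2Cl2, 0 °C; used at once without chromatography
Reagents that add atoms: phosphorus tribromide, BrP(Br)Br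
Why: Substitution of the electron-rich benzylic alcohol through its phosphite ester; the ring has no open position, so the reactive bromide cannot alkylate itself.

Step 7
Reactants: 10 benzyl alcohol; 11 trichloroethylene
Product: 13 benzyl (E)-1,2-dichloroethenyl ether, via potassium benzyl oxide 12 (not isolated)
Conditions: KH, THF, 0 °C; then 11, −40 °C → rt
Reagents that add atoms: none
Why: Alkoxide-induced dehydrochlorination of 11 to dichloroethyne and anti addition of the alkoxide give the (E)-dichlorovinyl ether, the standard precursor of alkoxyacetylides.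

Step 8
Reactants: 9 1-[2,4-bis(benzyloxy)-3-(bromomethyl)-6-methoxy-5-methylphenyl]butan-1-one; 13 benzyl (E)-1,2-dichloroethenyl ether
Product: 17 1-{2,4-bis(benzyloxy)-3-[3-(benzyloxy)prop-2-yn-1-yl]-6-methoxy-5-methylphenyl}butan-1-one, via benzyl chloroethynyl ether 14 (not isolated), via lithium benzyloxyacetylide 15 (not isolated), via benzyloxyethynylzinc chloride 16 (not isolated)
Conditions: 13 (1.5 equiv), n-BuLi (2.1 equiv per 13), THF, −78 °C; ZnCl2, −78 → 0 °C; then 9, Pd(PPh3)4 (5 mol %), 0 °C → rt; neutral work-up, Et3N-deactivated silica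
Reagents that add atoms: none
Why: β-Elimination and chlorine–lithium exchange give the lithium acetylide, transmetalation to zinc removes its basicity toward the ketone of 9, and a Negishi sp–sp3 coupling with the benzylic bromide under zerovalent palladium gives the ynol ether; everything stays at or below room temperature because benzyl ynol ethers undergo a [3,3] shift near 60 °C.

Step 9
Reactants: 17 1-{2,4-bis(benzyloxy)-3-[3-(benzyloxy)prop-2-yn-1-yl]-6-methoxy-5-methylphenyl}butan-1-one
Product: 18 3-(benzyloxy)-2-{[2,6-bis(benzyloxy)-3-butanoyl-4-methoxy-5-methylphenyl]methyl}cyclobut-2-en-1-one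
Conditions: AcCl (3 equiv), Et3N (3 equiv, slow addition), CH2Cl2, 0 °C → rt
Reagents that add atoms: acetyl chloride, CC(Cl)=O (source of ketene, C=C=O)
Why: [2+2] Cycloaddition of ketene with the ynol ether; the nucleophilic alkyne carbon remote from oxygen bonds to the ketene carbonyl carbon, which places the arylmethyl group on C2 and the benzyloxy group on C3, and the reaction runs below the rearrangement threshold of 17.

Step 10
Reactants: 19 1-(2,4,6-trihydroxyphenyl)butan-1-one
Product: 20 2-butanoyl-3,5-dihydroxy-6,6-dimethylcyclohexa-2,4-dien-1-one, via C-monomethyl ketone 2 (not isolated)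
Conditions: NaOMe (3 equiv), MeI (2.2 equiv), MeOH, 0 °C → rt; aq. HCl
Reagents that add atoms: iodomethane, CI
Why: Dearomatising double C-methylation of the phloroglucinol anion (classical preparation of acylfilicinic acids); the first methyl group makes its carbon the most nucleophilic one, so the second enters at the same carbon and gives the gem-dimethyl dienone.

Step 11
Reactants: 20 2-butanoyl-3,5-dihydroxy-6,6-dimethylcyclohexa-2,4-dien-1-one
Product: 21 2-butanoyl-3,5-dihydroxy-6,6-dimethyl-4-(prop-2-yn-1-yl)cyclohexa-2,4-dien-1-one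
Conditions: HC≡CCH2Br (1.1 equiv), NaOMe (1.1 equiv), MeOH, 0 °C → rt
Reagents that add atoms: 3-bromoprop-1-yne, C#CCBr
Why: C-Alkylation of the vinylogous acid anion in a protic medium, where hydrogen bonding to oxygen favours attack through the only CH carbon, which lies between two oxygenated carbons.

Step 12
Reactants: 21 2-butanoyl-3,5-dihydroxy-6,6-dimethyl-4-(prop-2-yn-1-yl)cyclohexa-2,4-dien-1-one; 10 benzyl alcohol
Product: 23 3,5-bis(benzyloxy)-2-butanoyl-6,6-dimethyl-4-(prop-2-yn-1-yl)cyclohexa-2,4-dien-1-one, via 5-O-benzyl enol ether 22 (not isolated)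
Conditions: BnOH (2.5 equiv), PPh3 (2.5 equiv), i-PrO2CN=NCO2i-Pr (2.5 equiv), THF, 0 °C → rt
Reagents that add atoms: benzyl alcohol (the second equivalent of 10), OCc1ccccc1
Why: Twofold Mitsunobu O-alkylation in which each cycle transfers the benzyl group of one molecule of 10, first to the free 5-hydroxyl (22) and then to the chelated 3-hydroxyl, so two molecules of 10 end up in 23. Both enolic hydroxyls are acidic enough to protonate the betaine, and the enolate attacks the benzyloxyphosphonium ion through oxygen because the carbons that could compete are fully substituted, which avoids the C-benzylation expected with a benzyl halide and carbonate.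

Step 13
Reactants: 23 3,5-bis(benzyloxy)-2-butanoyl-6,6-dimethyl-4-(prop-2-yn-1-yl)cyclohexa-2,4-dien-1-one
Product: 26 3,5-bis(benzyloxy)-2-butanoyl-6,6-dimethyl-4-(3-{[tri(propan-2-yl)silyl]oxy}prop-2-yn-1-yl)cyclohexa-2,4-dien-1-one, via dilithium enolate acetylide 24 (not isolated), via dilithium enolate ynolate 25 (not isolated)
Conditions: LiN(i-Pr)2 (2.2 equiv), THF, −78 °C; t-BuOOLi (from t-BuOOH and LiN(SiMe3)2, 1.2 equiv), −78 → 0 °C; i-Pr3SiCl (1.2 equiv), −78 °C → rt; pH 7 buffer
Reagents that add atoms: tert-butyl hydroperoxide (as its lithium salt), CC(C)(C)OO; chlorotri(propan-2-yl)silane, CC(C)[Si](Cl)(C(C)C)C(C)C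
Why: Two equivalents of amide base convert the ketone into its enolate, which protects it, and the alkyne into the acetylide; the sp carbanion is oxidised by the electrophilic peroxide oxygen to the ynolate, which the bulky chlorosilane silylates at oxygen, while the hindered lithium enolate is not silylated by i-Pr3SiCl at low temperature and is reprotonated on work-up.

Step 14
Reactants: 18 3-(benzyloxy)-2-{[2,6-bis(benzyloxy)-3-butanoyl-4-methoxy-5-methylphenyl]methyl}cyclobut-2-en-1-one; 26 3,5-bis(benzyloxy)-2-butanoyl-6,6-dimethyl-4-(3-{[tri(propan-2-yl)silyl]oxy}prop-2-yn-1-yl)cyclohexa-2,4-dien-1-one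
Product: 31 3,5-bis(benzyloxy)-4-{[4-(benzyloxy)-3-{[2,6-bis(benzyloxy)-3-butanoyl-4-methoxy-5-methylphenyl]methyl}-6-hydroxy-2-{[tri(propan-2-yl)silyl]oxy}phenyl]methyl}-2-butanoyl-6,6-dimethylcyclohexa-2,4-dien-1-one, via vinylketene 27 (not isolated), via 4-vinylcyclobutenone 28 (not isolated), via dienylketene 29 (not isolated), via cyclohexa-2,4-dienone 30 (not isolated)
Conditions: 26 (1.2 equiv), PhMe (0.3 M), 110 °C, sealed tube, Ar
Reagents that add atoms: none
Why: Thermal four-electron conrotatory opening of 18 gives vinylketene 27, whose carbonyl carbon (B6) is attacked by the oxygen-remote carbon of 26 (B1) in a [2+2] cycloaddition that also joins B3 to B2 and gives 28. A second four-electron opening of 28 gives dienylketene 29, and ring B closes by a six-electron disrotatory electrocyclisation in which B6 rejoins B5, giving 30, which enolises to the phenol. The closest known reaction is the Danheiser benzannulation of cyclobutenones with alkoxy- and siloxyalkynes. No stereocentre is formed; the quaternary carbon of 28 disappears on ring opening. The step needs one orientation of the [2+2], which the polarisation of the silyl ynol ether secures, placing the silyloxy group meta to the new hydroxyl and between the two arms. It also needs the ketene and the benzyloxyvinyl group cis in 29; an isomer with the vinyl group turned outward can reclose to 28 and open again. The silyl ynol ether has no sigmatropic or retro-ene pathway at this temperature, unlike a benzyl or tert-alkyl ynol ether. The driving force is the loss of four-membered-ring strain and the gain of an aromatic ring.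

Step 15
Reactants: 31 3,5-bis(benzyloxy)-4-{[4-(benzyloxy)-3-{[2,6-bis(benzyloxy)-3-butanoyl-4-methoxy-5-methylphenyl]methyl}-6-hydroxy-2-{[tri(propan-2-yl)silyl]oxy}phenyl]methyl}-2-butanoyl-6,6-dimethylcyclohexa-2,4-dien-1-one
Product: 32 3,5-bis(benzyloxy)-4-{[4,6-bis(benzyloxy)-3-{[2,6-bis(benzyloxy)-3-butanoyl-4-methoxy-5-methylphenyl]methyl}-2-{[tri(propan-2-yl)silyl]oxy}phenyl]methyl}-2-butanoyl-6,6-dimethylcyclohexa-2,4-dien-1-one
Conditions: BnBr, K2CO3, DMF, rt
Reagents that add atoms: benzyl bromide, BrCc1ccccc1
Why: Williamson benzylation of the single free phenol, so that the following acylation can only go to carbon; the aryl silyl ether and the vinylogous esters are inert to K2CO3 in DMF at room temperature.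

Step 16
Reactants: 32 3,5-bis(benzyloxy)-4-{[4,6-bis(benzyloxy)-3-{[2,6-bis(benzyloxy)-3-butanoyl-4-methoxy-5-methylphenyl]methyl}-2-{[tri(propan-2-yl)silyl]oxy}phenyl]methyl}-2-butanoyl-6,6-dimethylcyclohexa-2,4-dien-1-one
Product: 33 3,5-bis(benzyloxy)-4-{[2,4-bis(benzyloxy)-3-butanoyl-5-{[2,6-bis(benzyloxy)-3-butanoyl-4-methoxy-5-methylphenyl]methyl}-6-{[tri(propan-2-yl)silyl]oxy}phenyl]methyl}-2-butanoyl-6,6-dimethylcyclohexa-2,4-dien-1-one
Conditions: PrCO2H (3 equiv), (CF3CO)2O (3 equiv), CH2Cl2, 0 °C → rt; aq. NaHCO3
Reagents that add atoms: butanoic acid, CCCC(O)=O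
Why: Friedel–Crafts acylation by the mixed anhydride of butanoic and trifluoroacetic acid; B5 is the only ring carbon of the molecule that bears hydrogen and lies ortho to two benzyloxy groups and para to the silyloxy group, and the metal-free conditions are of the kind that acylates 1,3,5-tris(benzyloxy)benzene without ether cleavage.

Step 17
Reactants: 33 3,5-bis(benzyloxy)-4-{[2,4-bis(benzyloxy)-3-butanoyl-5-{[2,6-bis(benzyloxy)-3-butanoyl-4-methoxy-5-methylphenyl]methyl}-6-{[tri(propan-2-yl)silyl]oxy}phenyl]methyl}-2-butanoyl-6,6-dimethylcyclohexa-2,4-dien-1-one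
Product: 34 3,5-bis(benzyloxy)-4-{[2,4-bis(benzyloxy)-3-butanoyl-5-{[2,6-bis(benzyloxy)-3-butanoyl-4-methoxy-5-methylphenyl]methyl}-6-hydroxyphenyl]methyl}-2-butanoyl-6,6-dimethylcyclohexa-2,4-dien-1-one
Conditions: Bu4NF, AcOH, THF, 0 °C
Reagents that add atoms: none
Why: Fluoride cleaves the aryl silyl ether; the acetic acid buffer keeps the medium from becoming basic enough to touch the vinylogous esters or the bridges.

Step 18
Reactants: 34 3,5-bis(benzyloxy)-4-{[2,4-bis(benzyloxy)-3-butanoyl-5-{[2,6-bis(benzyloxy)-3-butanoyl-4-methoxy-5-methylphenyl]methyl}-6-hydroxyphenyl]methyl}-2-butanoyl-6,6-dimethylcyclohexa-2,4-dien-1-one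
Product: 35 Filixsäure, 2-butanoyl-4-{[3-butanoyl-5-[(3-butanoyl-2,6-dihydroxy-4-methoxy-5-methylphenyl)methyl]-2,4,6-trihydroxyphenyl]methyl}-3,5-dihydroxy-6,6-dimethylcyclohexa-2,4-dien-1-one
Conditions: H2 (1 atm), Pd/C (10 %), EtOAc–MeOH, rt; filtration, no basic or acidic work-up
Reagents that add atoms: none
Why: Hydrogenolysis of four aryl benzyl ethers and two benzyl enol ethers under neutral conditions; the enol ethers of ring A unveil the enolised triketone, and the chelated ketones and the bridges are not reduced at 1 atm.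

## Compound list

1 | 2-methylbenzene-1,3,5-triol (2-methylphloroglucinol) | Cc1c(O)cc(O)cc1O | starting material
2 | 1-(2,4,6-trihydroxy-3-methylphenyl)butan-1-one | CCCC(=O)c1c(O)cc(O)c(C)c1O | intermediate
3 | 1-[4-(benzyloxy)-2,6-dihydroxy-3-methylphenyl]butan-1-one | CCCC(=O)c1c(O)cc(OCc2ccccc2)c(C)c1O | intermediate
4 | 1-[4,6-bis(benzyloxy)-2-hydroxy-3-methylphenyl]butan-1-one | CCCC(=O)c1c(OCc2ccccc2)cc(OCc2ccccc2)c(C)c1O | intermediate
5 | 1-[4,6-bis(benzyloxy)-2-methoxy-3-methylphenyl]butan-1-one | CCCC(=O)c1c(OCc2ccccc2)cc(OCc2ccccc2)c(C)c1OC | intermediate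
6 | N-{[2,6-bis(benzyloxy)-3-butanoyl-4-methoxy-5-methylphenyl]methylidene}-N-methylmethanaminium chloride | CCCC(=O)c1c(OCc2ccccc2)c(C=[N+](C)C)c(OCc2ccccc2)c(C)c1OC.[Cl-] | intermediate
7 | 2,6-bis(benzyloxy)-3-butanoyl-4-methoxy-5-methylbenzaldehyde | CCCC(=O)c1c(OCc2ccccc2)c(C=O)c(OCc2ccccc2)c(C)c1OC | intermediate
8 | 1-[2,4-bis(benzyloxy)-3-(hydroxymethyl)-6-methoxy-5-methylphenyl]butan-1-one | CCCC(=O)c1c(OCc2ccccc2)c(CO)c(OCc2ccccc2)c(C)c1OC | intermediate
9 | 1-[2,4-bis(benzyloxy)-3-(bromomethyl)-6-methoxy-5-methylphenyl]butan-1-one | CCCC(=O)c1c(OCc2ccccc2)c(CBr)c(OCc2ccccc2)c(C)c1OC | intermediate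
10 | benzyl alcohol | OCc1ccccc1 | starting material
11 | trichloroethylene | ClC=C(Cl)Cl | starting material
12 | potassium benzyl oxide | [K+].[O-]Cc1ccccc1 | intermediate
13 | benzyl (E)-1,2-dichloroethenyl ether | Cl/C=C(/Cl)OCc1ccccc1 | intermediate
14 | benzyl chloroethynyl ether | ClC#COCc1ccccc1 | intermediate
15 | lithium (benzyloxy)acetylide | [Li+].[C-]#COCc1ccccc1 | intermediate
16 | [(benzyloxy)ethynyl]zinc chloride | Cl[Zn]C#COCc1ccccc1 | intermediate
17 | 1-{2,4-bis(benzyloxy)-3-[3-(benzyloxy)prop-2-yn-1-yl]-6-methoxy-5-methylphenyl}butan-1-one | CCCC(=O)c1c(OCc2ccccc2)c(CC#COCc2ccccc2)c(OCc2ccccc2)c(C)c1OC | intermediate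
18 | 3-(benzyloxy)-2-{[2,6-bis(benzyloxy)-3-butanoyl-4-methoxy-5-methylphenyl]methyl}cyclobut-2-en-1-one | O=C1CC(OCc2ccccc2)=C1Cc1c(OCc2ccccc2)c(C)c(OC)c(C(=O)CCC)c1OCc1ccccc1 | intermediate
19 | 1-(2,4,6-trihydroxyphenyl)butan-1-one | CCCC(=O)c1c(O)cc(O)cc1O | starting material
20 | 2-butanoyl-3,5-dihydroxy-6,6-dimethylcyclohexa-2,4-dien-1-one (butanoylfilicinic acid) | CCCC(=O)C1=C(O)C=C(O)C(C)(C)C1=O | intermediate
21 | 2-butanoyl-3,5-dihydroxy-6,6-dimethyl-4-(prop-2-yn-1-yl)cyclohexa-2,4-dien-1-one | CCCC(=O)C1=C(O)C(CC#C)=C(O)C(C)(C)C1=O | intermediate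
22 | 5-(benzyloxy)-2-butanoyl-3-hydroxy-6,6-dimethyl-4-(prop-2-yn-1-yl)cyclohexa-2,4-dien-1-one | CCCC(=O)C1=C(O)C(CC#C)=C(OCc2ccccc2)C(C)(C)C1=O | intermediate
23 | 3,5-bis(benzyloxy)-2-butanoyl-6,6-dimethyl-4-(prop-2-yn-1-yl)cyclohexa-2,4-dien-1-one | CCCC(=O)C1=C(OCc2ccccc2)C(CC#C)=C(OCc2ccccc2)C(C)(C)C1=O | intermediate
24 | dilithium salt of 23: (Z)-enolate of the butanoyl group and terminal acetylide | [Li+].[Li+].CC/C=C(\[O-])C1=C(OCc2ccccc2)C(CC#[C-])=C(OCc2ccccc2)C(C)(C)C1=O | intermediate
25 | dilithium (Z)-enolate ynolate formed from 24 by oxidation of the acetylide carbon | [Li+].[Li+].CC/C=C(\[O-])C1=C(OCc2ccccc2)C(CC#C[O-])=C(OCc2ccccc2)C(C)(C)C1=O | intermediate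
26 | 3,5-bis(benzyloxy)-2-butanoyl-6,6-dimethyl-4-(3-{[tri(propan-2-yl)silyl]oxy}prop-2-yn-1-yl)cyclohexa-2,4-dien-1-one | CCCC(=O)C1=C(OCc2ccccc2)C(CC#CO[Si](C(C)C)(C(C)C)C(C)C)=C(OCc2ccccc2)C(C)(C)C1=O | intermediate
27 | 3-(benzyloxy)-2-{[2,6-bis(benzyloxy)-3-butanoyl-4-methoxy-5-methylphenyl]methyl}buta-1,3-dien-1-one (vinylketene) | O=C=C(Cc1c(OCc2ccccc2)c(C)c(OC)c(C(=O)CCC)c1OCc1ccccc1)C(OCc1ccccc1)=C | intermediate
28 | 4-[1-(benzyloxy)ethenyl]-4-{[2,6-bis(benzyloxy)-3-butanoyl-4-methoxy-5-methylphenyl]methyl}-2-{[2,6-bis(benzyloxy)-5-butanoyl-3,3-dimethyl-4-oxocyclohexa-1,5-dien-1-yl]methyl}-3-{[tri(propan-2-yl)silyl]oxy}cyclobut-2-en-1-one (racemic) | O=C1C(CC2=C(OCc3ccccc3)C(C)(C)C(=O)C(C(=O)CCC)=C2OCc2ccccc2)=C(O[Si](C(C)C)(C(C)C)C(C)C)C1(Cc1c(OCc2ccccc2)c(C)c(OC)c(C(=O)CCC)c1OCc1ccccc1)C(OCc1ccccc1)=C | intermediate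
29 | (3E)-5-(benzyloxy)-4-{[2,6-bis(benzyloxy)-3-butanoyl-4-methoxy-5-methylphenyl]methyl}-2-{[2,6-bis(benzyloxy)-5-butanoyl-3,3-dimethyl-4-oxocyclohexa-1,5-dien-1-yl]methyl}-3-{[tri(propan-2-yl)silyl]oxy}hexa-1,3,5-trien-1-one (dienylketene, ketene carbon and benzyloxyvinyl group cis) | O=C=C(CC1=C(OCc2ccccc2)C(C)(C)C(=O)C(C(=O)CCC)=C1OCc1ccccc1)/C(O[Si](C(C)C)(C(C)C)C(C)C)=C(/Cc1c(OCc2ccccc2)c(C)c(OC)c(C(=O)CCC)c1OCc1ccccc1)C(OCc1ccccc1)=C | intermediate
30 | 5-(benzyloxy)-4-{[2,6-bis(benzyloxy)-3-butanoyl-4-methoxy-5-methylphenyl]methyl}-2-{[2,6-bis(benzyloxy)-5-butanoyl-3,3-dimethyl-4-oxocyclohexa-1,5-dien-1-yl]methyl}-3-{[tri(propan-2-yl)silyl]oxy}cyclohexa-2,4-dien-1-one | O=C1CC(OCc2ccccc2)=C(Cc2c(OCc3ccccc3)c(C)c(OC)c(C(=O)CCC)c2OCc2ccccc2)C(O[Si](C(C)C)(C(C)C)C(C)C)=C1CC1=C(OCc2ccccc2)C(C)(C)C(=O)C(C(=O)CCC)=C1OCc1ccccc1 | intermediate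
31 | 3,5-bis(benzyloxy)-4-{[4-(benzyloxy)-3-{[2,6-bis(benzyloxy)-3-butanoyl-4-methoxy-5-methylphenyl]methyl}-6-hydroxy-2-{[tri(propan-2-yl)silyl]oxy}phenyl]methyl}-2-butanoyl-6,6-dimethylcyclohexa-2,4-dien-1-one (ring B: B6 OH, B5 H, B4 OBn, B2 silyl ether) | Oc1cc(OCc2ccccc2)c(Cc2c(OCc3ccccc3)c(C)c(OC)c(C(=O)CCC)c2OCc2ccccc2)c(O[Si](C(C)C)(C(C)C)C(C)C)c1CC1=C(OCc2ccccc2)C(C)(C)C(=O)C(C(=O)CCC)=C1OCc1ccccc1 | intermediate
32 | 3,5-bis(benzyloxy)-4-{[4,6-bis(benzyloxy)-3-{[2,6-bis(benzyloxy)-3-butanoyl-4-methoxy-5-methylphenyl]methyl}-2-{[tri(propan-2-yl)silyl]oxy}phenyl]methyl}-2-butanoyl-6,6-dimethylcyclohexa-2,4-dien-1-one | c1ccccc1COc1cc(OCc2ccccc2)c(Cc2c(OCc3ccccc3)c(C)c(OC)c(C(=O)CCC)c2OCc2ccccc2)c(O[Si](C(C)C)(C(C)C)C(C)C)c1CC1=C(OCc2ccccc2)C(C)(C)C(=O)C(C(=O)CCC)=C1OCc1ccccc1 | intermediate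
33 | 3,5-bis(benzyloxy)-4-{[2,4-bis(benzyloxy)-3-butanoyl-5-{[2,6-bis(benzyloxy)-3-butanoyl-4-methoxy-5-methylphenyl]methyl}-6-{[tri(propan-2-yl)silyl]oxy}phenyl]methyl}-2-butanoyl-6,6-dimethylcyclohexa-2,4-dien-1-one | CCCC(=O)c1c(OCc2ccccc2)c(CC2=C(OCc3ccccc3)C(C)(C)C(=O)C(C(=O)CCC)=C2OCc2ccccc2)c(O[Si](C(C)C)(C(C)C)C(C)C)c(Cc2c(OCc3ccccc3)c(C)c(OC)c(C(=O)CCC)c2OCc2ccccc2)c1OCc1ccccc1 | intermediate
34 | 3,5-bis(benzyloxy)-4-{[2,4-bis(benzyloxy)-3-butanoyl-5-{[2,6-bis(benzyloxy)-3-butanoyl-4-methoxy-5-methylphenyl]methyl}-6-hydroxyphenyl]methyl}-2-butanoyl-6,6-dimethylcyclohexa-2,4-dien-1-one | CCCC(=O)c1c(OCc2ccccc2)c(CC2=C(OCc3ccccc3)C(C)(C)C(=O)C(C(=O)CCC)=C2OCc2ccccc2)c(O)c(Cc2c(OCc3ccccc3)c(C)c(OC)c(C(=O)CCC)c2OCc2ccccc2)c1OCc1ccccc1 | intermediate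
35 | Filixsäure, 2-butanoyl-4-{[3-butanoyl-5-[(3-butanoyl-2,6-dihydroxy-4-methoxy-5-methylphenyl)methyl]-2,4,6-trihydroxyphenyl]methyl}-3,5-dihydroxy-6,6-dimethylcyclohexa-2,4-dien-1-one (no stereocentre) | CCCC(=O)C1=C(O)C(Cc2c(O)c(Cc3c(O)c(C)c(OC)c(C(=O)CCC)c3O)c(O)c(C(=O)CCC)c2O)=C(O)C(C)(C)C1=O | target

## Step count and least certain steps

Total: 18 steps. Longest linear sequence: 13 steps (steps 1–6, 8, 9 and 14–18, from 1).

**Step 14 (key step).** Three processes may stop it. The electrocyclic opening of 18 may be slow, because the 3-benzyloxy group stabilises the cyclobutenone as a vinylogous ester. The [2+2] joins a fully substituted ketene carbon to a hindered alkyne carbon, so dimerisation of 27 or its capture by the phenol already formed may win. Prolonged heating may also erode the benzyl enol ethers.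
Fallback, from 20, 19 and 5, back to the route at 35: the ring B hub is given up and the bridges are made by classical Mannich and quinone-methide chemistry. Aminomethylation of 20 with dimethyl(methylidene)ammonium iodide gives the Mannich base 2-butanoyl-4-[(dimethylamino)methyl]-3,5-dihydroxy-6,6-dimethylcyclohexa-2,4-dien-1-one F1. Heating F1 with an excess of 19 expels dimethylamine, and a ring carbon of 19 traps the quinone-methide-type intermediate, giving the A–B dimer 2-butanoyl-4-[(3-butanoyl-2,4,6-trihydroxyphenyl)methyl]-3,5-dihydroxy-6,6-dimethylcyclohexa-2,4-dien-1-one F2. Hydrogenolysis of 5 gives 1-(4,6-dihydroxy-2-methoxy-3-methylphenyl)butan-1-one F3, which is aminomethylated at its only open carbon to 1-{3-[(dimethylamino)methyl]-2,4-dihydroxy-6-methoxy-5-methylphenyl}butan-1-one F4. Heating F4 with F2, whose ring B has one open carbon left, closes the second bridge and gives 35. This costs convergence and needs separation from symmetrical by-products.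

**Step 13.** Chemoselectivity within the dianion may fail: the peroxide may oxidise the enolate, the enolate may be silylated, or the amide base may induce rearrangement of the benzyl enol ethers.
Fallback, from 23, back at 26: the acetylide is made by halogen–metal exchange instead of deprotonation, so neither amide base nor enolate is involved. Bromination of the alkyne C–H (N-bromosuccinimide, AgNO3 cat., acetone) gives 3,5-bis(benzyloxy)-4-(3-bromoprop-2-yn-1-yl)-2-butanoyl-6,6-dimethylcyclohexa-2,4-dien-1-one F5. Bromine–magnesium exchange with i-PrMgCl·LiCl at −78 °C gives the alkynylmagnesium chloride F6, which is oxidised with t-BuOOLi and silylated with i-Pr3SiCl to give 26.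

**Step 8 (with step 9).** The benzyl ynol ether may be lost by [3,3] rearrangement or acid-induced hydration during coupling and isolation, and the hindered benzylic bromide may homocouple.
Fallback, from 9, back at 18: the four-membered ring is bought rather than built, and no ynol ether is made. Commercial 3-ethoxycyclobut-2-en-1-one is converted by acid-catalysed exchange with 10 into 3-(benzyloxy)cyclobut-2-en-1-one F7. N-Bromosuccinimide brominates the enol-ether carbon to give 3-(benzyloxy)-2-bromocyclobut-2-en-1-one F8. Zinc dust with LiCl in THF inserts into 9 to give {[2,6-bis(benzyloxy)-3-butanoyl-4-methoxy-5-methylphenyl]methyl}zinc bromide F9. A Negishi coupling of F9 with F8 under Pd(PPh3)4 gives 18.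

**Step 2.** Discrimination between the two ortho hydroxyls may be incomplete, with benzylation at the hydroxyl next to the methyl group; the wrong oxygen would then be methylated in step 3.
Fallback, from 1, back at 7: the order of events is changed so that the methyl ether is made at the most acidic hydroxyl. Vilsmeier–Haack formylation of 1 gives 2,4,6-trihydroxy-3-methylbenzaldehyde F10. One equivalent of MeI with K2CO3 methylates the hydroxyl para to the formyl group and gives 2,6-dihydroxy-4-methoxy-3-methylbenzaldehyde F11. Friedel–Crafts butanoylation at the only open carbon gives 3-butanoyl-2,6-dihydroxy-4-methoxy-5-methylbenzaldehyde F12. Exhaustive benzylation of the two chelated hydroxyls gives 7.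

**Step 16.** Acylation may be slow at the crowded B5 position, and the acid may remove benzyl groups from the ring A enol ethers.
Fallback, from 31, back at 35: the acylation is moved to the end. Bu4NF frees the B2 hydroxyl and gives the diol F13. Hydrogenolysis over Pd/C gives the fully deprotected B5-unsubstituted trimer F14. Butanoic anhydride with BF3·OEt2 then acylates B5, the only open ring carbon, and gives 35. This is one step shorter but exposes the unprotected bridges to a Lewis acid, so exchange of the bridges becomes the risk.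

## Further compounds

F1 | step 14 | 2-butanoyl-4-[(dimethylamino)methyl]-3,5-dihydroxy-6,6-dimethylcyclohexa-2,4-dien-1-one | CCCC(=O)C1=C(O)C(CN(C)C)=C(O)C(C)(C)C1=O
F2 | step 14 | 2-butanoyl-4-[(3-butanoyl-2,4,6-trihydroxyphenyl)methyl]-3,5-dihydroxy-6,6-dimethylcyclohexa-2,4-dien-1-one | CCCC(=O)C1=C(O)C(Cc2c(O)cc(O)c(C(=O)CCC)c2O)=C(O)C(C)(C)C1=O
F3 | step 14 | 1-(4,6-dihydroxy-2-methoxy-3-methylphenyl)butan-1-one | CCCC(=O)c1c(O)cc(O)c(C)c1OC
F4 | step 14 | 1-{3-[(dimethylamino)methyl]-2,4-dihydroxy-6-methoxy-5-methylphenyl}butan-1-one | CCCC(=O)c1c(O)c(CN(C)C)c(O)c(C)c1OC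
F5 | step 13 | 3,5-bis(benzyloxy)-4-(3-bromoprop-2-yn-1-yl)-2-butanoyl-6,6-dimethylcyclohexa-2,4-dien-1-one | CCCC(=O)C1=C(OCc2ccccc2)C(CC#CBr)=C(OCc2ccccc2)C(C)(C)C1=O
F6 | step 13 | {3-[2,6-bis(benzyloxy)-5-butanoyl-3,3-dimethyl-4-oxocyclohexa-1,5-dien-1-yl]prop-1-yn-1-yl}magnesium chloride | CCCC(=O)C1=C(OCc2ccccc2)C(CC#C[Mg]Cl)=C(OCc2ccccc2)C(C)(C)C1=O
F7 | step 8 | 3-(benzyloxy)cyclobut-2-en-1-one | O=C1CC(OCc2ccccc2)=C1
F8 | step 8 | 3-(benzyloxy)-2-bromocyclobut-2-en-1-one | O=C1CC(OCc2ccccc2)=C1Br
F9 | step 8 | {[2,6-bis(benzyloxy)-3-butanoyl-4-methoxy-5-methylphenyl]methyl}zinc bromide | CCCC(=O)c1c(OCc2ccccc2)c(C[Zn]Br)c(OCc2ccccc2)c(C)c1OC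
F10 | step 2 | 2,4,6-trihydroxy-3-methylbenzaldehyde | Cc1c(O)cc(O)c(C=O)c1O
F11 | step 2 | 2,6-dihydroxy-4-methoxy-3-methylbenzaldehyde | COc1cc(O)c(C=O)c(O)c1C
F12 | step 2 | 3-butanoyl-2,6-dihydroxy-4-methoxy-5-methylbenzaldehyde | CCCC(=O)c1c(O)c(C=O)c(O)c(C)c1OC
F13 | step 16 | 3,5-bis(benzyloxy)-4-{[4-(benzyloxy)-3-{[2,6-bis(benzyloxy)-3-butanoyl-4-methoxy-5-methylphenyl]methyl}-2,6-dihydroxyphenyl]methyl}-2-butanoyl-6,6-dimethylcyclohexa-2,4-dien-1-one | Oc1cc(OCc2ccccc2)c(Cc2c(OCc3ccccc3)c(C)c(OC)c(C(=O)CCC)c2OCc2ccccc2)c(O)c1CC1=C(OCc2ccccc2)C(C)(C)C(=O)C(C(=O)CCC)=C1OCc1ccccc1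
F14 | step 16 | 2-butanoyl-4-{[3-[(3-butanoyl-2,6-dihydroxy-4-methoxy-5-methylphenyl)methyl]-2,4,6-trihydroxyphenyl]methyl}-3,5-dihydroxy-6,6-dimethylcyclohexa-2,4-dien-1-one | CCCC(=O)C1=C(O)C(Cc2c(O)c(Cc3c(O)c(C)c(OC)c(C(=O)CCC)c3O)c(O)cc2O)=C(O)C(C)(C)C1=O
A1 | alternative 1 | butanoyl ring B with free B2 and B6 hydroxyls, B4 benzyl ether and the protected ring A and ring C arms, both lacking their butanoyl groups | CCCC(=O)c1c(O)c(CC2=C(OCc3ccccc3)C(C)(C)C(=O)C=C2OCc3ccccc3)c(O)c(Cc2c(OCc3ccccc3)c(C)c(OC)cc2OCc3ccccc3)c1OCc1ccccc1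
A2 | alternative 1 | 1-methoxy-1,3-bis(trimethylsilyloxy)buta-1,3-diene carrying the protected ring A methyl arm on C2 and the protected ring C methyl arm on C4 | COC(O[Si](C)(C)C)=C(CC1=C(OCc2ccccc2)C(C)(C)C(=O)C=C1OCc1ccccc1)C(O[Si](C)(C)C)=CCc1c(OCc2ccccc2)c(C)c(OC)cc1OCc1ccccc1
A3 | alternative 1 | 1-(benzyloxy)hex-1-yn-3-one | CCCC(=O)C#COCc1ccccc1
A4 | alternative 2 | ring C phenol (C2 OH free, C6 benzyl ether, C5 unsubstituted) on the protected A–B unit | Cc1c(O)c(Cc3c(OCc4ccccc4)c(C(=O)CCC)c(OCc4ccccc4)c(CC4=C(OCc5ccccc5)C(C)(C)C(=O)C(C(=O)CCC)=C4OCc5ccccc5)c3OCc3ccccc3)c(OCc2ccccc2)cc1OC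
A5 | alternative 2 | 3-(benzyloxy)-4-(arylmethyl)cyclobut-2-en-1-one whose aryl group is the protected A–B unit (racemic) | O=C1C=C(OCc2ccccc2)C1Cc1c(OCc2ccccc2)c(C(=O)CCC)c(OCc2ccccc2)c(CC2=C(OCc3ccccc3)C(C)(C)C(=O)C(C(=O)CCC)=C2OCc2ccccc2)c1OCc1ccccc1
A6 | alternative 2 | 1-methoxyprop-1-yne | CC#COC
A7 | alternative 3 | complete ring C (free C2 and C6 hydroxyls, C4 OMe, C5 butanoyl) on the protected A–B unit lacking both butanoyl groups | CCCC(=O)c1c(O)c(Cc2c(OCc3ccccc3)cc(OCc3ccccc3)c(CC3=C(OCc4ccccc4)C(C)(C)C(=O)C=C3OCc4ccccc4)c2OCc2ccccc2)c(O)c(C)c1OC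
A8 | alternative 3 | 1-methoxy-1,3-bis(trimethylsilyloxy)penta-1,3-diene carrying the protected A–B arylmethyl group on C2 | COC(O[Si](C)(C)C)=C(Cc1c(OCc2ccccc2)cc(OCc2ccccc2)c(CC2=C(OCc3ccccc3)C(C)(C)C(=O)C=C2OCc2ccccc2)c1OCc1ccccc1)C(O[Si](C)(C)C)=CC
A9 | alternative 3 | 1-methoxyhex-1-yn-3-one | CCCC(=O)C#COC
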